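The catalyst dies here. On the list of suspects, capture agent turns catalyst intermediate A into trapped intermediate, so product stops. The amount made per catalyst before that is what you would call the partition ratio.

| setting | Friday's | Saturday's | flask |
|---|---|---|---|
| starting material | 0.30 M | 0.30 M | 0.30 M |
| capture agent | 0.045 M | 0.18 M | 0.0900 M |
| gas | 21 mM (held) | 21 mM (held) | 21 mM (held) |
| free catalyst | 1 mol% | 1 mol% | 1 mol% |
| remark | run made earlier | run made earlier |  |

| run | time / h | product / % | starting material / % |
|---|---|---|---|
| Friday's | 0.250 | 12.4 | 86.6 |
| Friday's | 0.667 | 20.4 | 78.6 |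
| Friday's | 1.33 | 23.9 | 75.2 |
| Friday's | 2.00 | 24.7 | 75.1 |
| Friday's | 3.00 | 25.1 | 74.2 |
| Friday's | 4.00 | 25.1 | 74.5 |
| Saturday's | 0.667 | 3.8 | 95.6 |
| Saturday's | 1.33 | 3.7 | 95.1 |
| Saturday's | 2.00 | 4.0 | 95.1 |
| Saturday's | 2.50 | 2.8 | 94.8 |
| Saturday's | 3.00 | 5.0 | 95.1 |
| Saturday's | 4.00 | 3.4 | 94.8 |

(each reading ± 0.5 percentage points)

1. factor on the rate of making product when 10% of the starting material are converted if free catalyst is charged twice over
2. factor on the rate when 10% of the starting material are converted if free catalyst is charged at 10 mol% instead

Friday's product levels off near 25.1%, which is 25.1 rounds per catalyst. Saturday's stays near 3.78%, or 3.78 rounds.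

If each round carried the same risk, the plateau would fall inversely with c(capture agent). Friday then promises this flask 12.5%, but Saturday promises 7.57%. The rule cheats: plateau times c(capture agent) is 0.00681 M on Saturday, less than Friday's 0.0113 M. My guess at the reason is that capture already runs at the start, while no partner is dissolved. This flask's c(capture agent) is twice Friday's and half Saturday's, so I take the geometric middle of the two plateaus, 9.74%.

Starting material plus product also fall short of the charge, by 0.55 percentage points on Friday and 1.3 points on Saturday, which is about the catalyst loading. Trapped catalyst seems to keep its starting material. So plateau plus loading gives this flask 10.7%, the conversion ceiling: the conversion at which it stops.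

The mark of 10% therefore lies 0.74 points below the ceiling. Friday's tail closes on its plateau at 2.38 h⁻¹. Doubled for this flask, that is 4.77 h⁻¹, and times the distance left it gives 0.0107 M h⁻¹. If the rounds per catalyst stayed the same, doubling the catalyst would double the ceiling, and my factor would be 15.4; that is an assumption. At 10 mol% the same assumption gives 131, with a ceiling of 107%, above the charge, so the assumption cannot hold at that loading. No earlier run changes the catalyst, so both factors are guesses.

The forecast gives 12 (5 to 35) and 35 (12 to 110), adding “Both factors are highly uncertain”.

The flask gives 4.54 and 11.6, under my 15.4 and 131.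

    starting material + free catalyst ⇌ catalyst intermediate A (K = 19.6 M⁻¹, k = 211 M⁻¹ min⁻¹)
    partner + catalyst intermediate A ⇌ catalyst intermediate B (K = 1200 M⁻¹, k = 2920 M⁻¹ min⁻¹)
    catalyst intermediate B → catalyst intermediate C (k = 13.0 min⁻¹)
    catalyst intermediate C → free catalyst + product (k = 76.6 min⁻¹)
    catalyst intermediate A + capture agent → trapped intermediate (k = 6.50 M⁻¹ min⁻¹)
    gas ⇌ partner, rate k6*(csat - [partner]) (kL = 0.167 min⁻¹)

At 10% conversion, reached at 0.366 h, the rate with the original loading is 0.0180 M h⁻¹, above my 0.0107 M h⁻¹. At 6.00 h this flask holds 10.1% product beside 89% of its starting material, so its conversion stands at 11.0%, above my estimated ceiling of 10.7%.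

The readings are calculated on assumed constants.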